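# Proposal: synthesis of CNP0407146.3 (25) by 6-exo opening of a Sharpless epoxide with a C3 hydroperoxide

## The problem

Target 25 is a plakortolide-type peroxylactone in which a 1,2-dioxane and a γ-butyrolactone share the C3–C4 bond in a cis fusion (numbering used throughout: C1 lactone carbonyl, C2 lactone CH2, C3 fusion CH on the peroxide, C4 fusion carbon with methyl and lactone oxygen, C5 ring CH2, C6 peroxide carbon with methyl and the 10-phenyldecyl chain; 3S,4S,6R). Two of the three stereocentres, C4 and C6, are fully substituted C–O carbons that face each other across C5. They are too far apart and too similar in their substituents for one to set the other reliably, so each needs its own source of chirality. C3 is the only hydrogen-bearing centre, lies next to C4, and can be set late under substrate control. Once the O–O bond exists it excludes catalytic hydrogenation, low-valent metals, hot phosphines and most radical chemistry, and in the finished peroxylactone C3–H and the acidic C2 hydrogens invite base-induced loss of the peroxide (Kornblum–DeLaMare fragmentation or E1cB expulsion from C3). The side chain is only CH2 groups and a phenyl ring and is best attached late to a one-carbon handle on C6. The feature that makes the key step possible is that C6 is a tertiary C–O carbon whose chain can be grown from an aldehyde on the neighbouring carbon: C6 plus two extra carbons (C7, C8) is the tertiary end of a 2,3-epoxy alcohol, and C3, five atoms away, can stand at the ketone oxidation level and carry a hydroperoxide that reaches C6 through a six-membered transition state.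

## Retrosynthesis

**Lactone C1–O bond (25 ⇒ 24 ⇒ 23).** The lactone is opened first. In hydroxy ester 24 (from silyl ether 23) the tertiary hydroxyl and the CH2CO2Me arm are cis on neighbouring carbons, so the forward step needs only mild acid. Closing the lactone last means the base-sensitive β-peroxy lactone never meets anything harsher than dilute acid.

**C3–H bond (23 ⇒ 22).** The C3 hydrogen is traced to hydride addition to the peroxycarbenium ion from methyl peroxyketal 22. Keeping C3 at the ketone level until here means no earlier intermediate has a hydrogen on a peroxide-bearing carbon, and the C3 configuration need not be controlled when the peroxide is introduced. The reduction is placed before lactonisation. In the monocyclic ion the C4 silyloxy group can stand axial and send hydride to the opposite face through a chair with both methyl groups equatorial. In the lactone the C4–O bond would be held near the plane of the ion and the C4 methyl group would become the perpendicular substituent, steering hydride toward the trans-fused epimer (the sense known for conjugate hydride addition to angularly methylated hydrindenones). The forward reaction must ionise the exocyclic C–OMe bond and not the ring C–O bond.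

**Side chain (22 ⇒ 21 ⇒ 15 + 20).** The chain is cut between its first two carbons: alkene 21 comes from aldehyde 15 and ylide 20, and diimide saturates it. Ylide 20 comes from phosphonium salt 19, made from 9-phenylnonanoic acid 16 through alcohol 17 and bromide 18. A cut further along the chain would need sp3–sp3 coupling with reducing metals next to the O–O bond. The aldehyde on C6 cannot enolise and falls out of the key step at no extra cost.

**Aldehyde handle (15 ⇒ 14).** Aldehyde 15 is the glycol-cleavage product of diol 14, which is exactly what an opened 2,3-epoxy alcohol leaves behind.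

**Key disconnection, C6–O bond (14 ⇒ 13).** The C6–O bond of the dioxane is cut and the C7 hydroxyl is recognised as the former epoxide oxygen. Precursor 13 is acyclic: an α-methoxy hydroperoxide at C3 and a trisubstituted (2R,3R)-epoxy alcohol. This cut creates C6 with inversion from a centre that Sharpless chemistry sets under reagent control. The neighbouring C3–O cut would need intermolecular perhydrolysis of the epoxide with excess concentrated H2O2; it is kept as a reserve. An O–O cut has no practical forward reaction. The forward step must open the epoxide at the tertiary carbon (6-exo) without ionising the peroxyketal.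

**C3 peroxide oxygens (13 ⇒ 12).** The hydroperoxy ketal is not made by acid exchange of a ketal with H2O2. The C3 ketal is flanked by an ester-bearing CH2 and a silyloxy-substituted quaternary carbon and would ionise more slowly than the trisubstituted epoxide opens, so the order of bond formation would be lost. Both peroxide oxygens are instead traced to ozone: the O-methyl oxime 12 is cleaved to the C3 carbonyl oxide, which methanol traps at −78 °C under neutral conditions.

**Epoxide (12 ⇒ 11).** The epoxide comes from E-allylic alcohol 11 by Sharpless asymmetric epoxidation. Reagent control is needed because C4 is remote. The (2R,3R) epoxide from D-(−)-tartrate is the one that gives 6R in 25 after inversion.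

**C2–C3 bond (11 ⇒ 9 ⇒ 8).** Oxime ether 11 comes from β-keto ester 9 through the bis-silyl oxime ether 10. Ketone 9 is cut at C2–C3 into methyl acetate and α-silyloxy ester 8 (Claisen condensation). The silyl ether on C4 is essential here: a free γ-alkoxide would close a tetronic acid.

**C4–C5 bond (8 ⇒ 7 ⇒ 6 ⇒ 3 + 4 ⇒ 1 + 2).** Ester 8 is the silylated form of diol ester 7, the methanolysis product of dioxolanone 6. Dioxolanone 6 is cut at C4–C5 into the lactic acid acetal 3 (as enolate 5) and allylic chloride 4, and 3 comes from (R)-lactic acid 1 and pivalaldehyde 2. Alkylation trans to the tert-butyl group gives net retention, and since the incoming CH2 outranks methyl, (R)-lactic acid gives 4S. The E geometry of 4 becomes the relative configuration of the epoxide.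

## Roads not taken

**Alternative 1:** peroxy-Prins bicyclisation. The cut removes C5–C6, C6–O and C4–O at once, leaving the allylic hydroperoxide tert-butyl (3S)-3-hydroperoxy-4-methylpent-4-enoate A2 and the ynone ketal (12,12-dimethoxytridec-10-yn-1-yl)benzene A3.
- Forward step: ketal exchange joins A2 to A3 through the peroxide, TMSOTf generates a peroxycarbenium ion at C6, the isopropenyl CH2 attacks it, and the tert-butyl ester captures the C4 cation with loss of isobutene. This gives the alkynyl peroxylactone A1; diimide would then saturate the triple bond.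
- Merits: very high convergence (three bonds, both rings, the whole skeleton), no ylide chemistry on a peroxide, and cis fusion guaranteed by the tethered ester.
- Weak points: A2 is a secondary allylic hydroperoxide that must be enantiopure and is the only source of absolute configuration. C4 and C6 are both created in one cationic cascade; C6 selectivity rests on the small steric difference between methyl and a linear alkynyl group, and the C4 cation can lose a proton instead of being trapped. The propargylic cation can also be attacked at the alkyne terminus.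
- Comparison: this road is clearly shorter. The chosen plan sets against it independent stereocontrol (C4 from lactic acid, C6 from a Sharpless epoxide) and a ring closure with a predictable regio- and stereochemical course.

**Alternative 2:** iodolactonisation of a dihydrodioxine. The cut is the lactone C4–O bond of the C5-iodo lactone A4, going back to methyl 2-[(3S,6S)-6-(hydroxymethyl)-4,6-dimethyl-3,6-dihydro-1,2-dioxin-3-yl]acetate A5. The cis relationship across the peroxide in A5 would come from a singlet-oxygen [4+2] cycloaddition within a seven-membered ring that is cleaved afterwards.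
- Forward step: iodine activates the C4=C5 bond of A5 and the ester carbonyl of the C3 arm attacks C4 from its own face (5-exo), giving A4 with iodine on C5. Deiodination, oxidation of the hydroxymethyl group and the same Wittig/diimide sequence would follow.
- Merits: the tethered lactonisation relays C3 to C4 with certainty. This relay is more secure than the hydride delivery of step 16 here.
- Weak points: the cycloaddition substrate is achiral or racemic, so absolute configuration needs a resolution or desymmetrisation. The C–I bond must be removed by a radical chain reduction whose chain carriers also attack O–O bonds. The chain would be attached with a basic ylide on the finished, base-sensitive peroxylactone.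
- Comparison: similar length. The chosen plan has absolute control from two cheap chiral sources and no halogen to remove, at the price of a less certain C3 step, for which a thermodynamic remedy is held in reserve.

**Alternative 3:** ring-closing metathesis across a dialkyl peroxide. The cut is the C4=C5 bond of dihydrodioxine A6; the precursor is the acyclic peroxide tert-butyl (3S)-4-methyl-3-{[(3R)-3-methyl-13-phenyltridec-1-en-3-yl]peroxy}pent-4-enoate A7.
- Forward step: the second-generation Hoveyda–Grubbs catalyst joins the isopropenyl group on C3 with the vinyl group on C6 of A7 to give A6. A later acid- or iodine-mediated lactonisation onto C4 would complete the bicycle.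
- Merits: C3 and C6 are set before the ring exists, the full chain is present from the start, and no peroxyketal reduction is needed. If A7 were in hand, the rest would be shorter than steps 10–17 here.
- Weak points: A7 joins a secondary allylic carbon (β to an ester) and a tertiary allylic carbon through O–O. Alkylating a tertiary hydroperoxide with such a secondary electrophile competes with elimination and SN2′ and puts the C3 configuration at risk. The closure must form a trisubstituted alkene from a 1,1-disubstituted and an allylically quaternary olefin, and ruthenium carbenes are not inert toward peroxides over long reaction times.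
- Comparison: the chosen plan replaces the difficult C–O–O–C assembly by an intramolecular epoxide opening of defined stereochemical course, and pays for it with the oxidation-state adjustment at C3.

Key step: step 9

Remarks on the chemistry: compounds 13, 14, 15, 21 and 22 are carried as both C3 epimers and 10–12 as E/Z oxime ethers; both elements are erased (steps 8 and 16), so their SMILES leave these positions open. Compounds 1, 2, 4 and 16 are taken as purchased.

## Route

Step 1
Reactants: 1 (R)-lactic acid; 2 pivalaldehyde
Product: 3 (2R,5R)-2-tert-butyl-5-methyl-1,3-dioxolan-4-one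
Conditions: TsOH·H2O (cat.), H2SO4 (cat.), pentane, reflux (Dean–Stark); crystallisation at −78 °C
Reagents that add atoms: none
Why: Acid-catalysed acetalisation with azeotropic removal of water; the cis (2R,5R) acetal is the major, crystalline isomer and stores the lactate configuration in the acetal carbon so that C4 can be rebuilt after enolisation (self-regeneration of the stereocentre).

Step 2
Reactants: 3 (2R,5R)-2-tert-butyl-5-methyl-1,3-dioxolan-4-one; 4 (E)-4-chloro-3-methylbut-2-en-1-yl acetate
Product: 6 (2R,5S)-5-[(2E)-4-acetoxy-2-methylbut-2-en-1-yl]-2-tert-butyl-5-methyl-1,3-dioxolan-4-one, via dioxolanone lithium enolate 5 (not isolated)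
Conditions: LiN(iPr)2, THF, −78 °C; then 4, DMPU, −78 → −30 °C
Reagents that add atoms: none
Why: Enolate alkylation with self-regeneration of the stereocentre: planar enolate 5 is shielded on one face by the acetal tert-butyl group, so the primary allylic chloride (about as reactive in SN2 as a primary alkyl iodide) is attacked trans to it, fixing C4 as S with net retention; the cold SN2 step should outrun acyl transfer from the acetate and leaves the E alkene untouched.

Step 3
Reactants: 6 (2R,5S)-5-[(2E)-4-acetoxy-2-methylbut-2-en-1-yl]-2-tert-butyl-5-methyl-1,3-dioxolan-4-one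
Product: 7 methyl (2S,4E)-2,6-dihydroxy-2,4-dimethylhex-4-enoate
Conditions: K2CO3 (0.3 equiv), MeOH, 0 °C → rt
Reagents that add atoms: methanol, CO
Why: Base-catalysed transesterification: methoxide opens the acylal-type lactone, the hemiacetal alkoxide sheds pivalaldehyde and the allylic acetate is methanolysed in the same operation; C4 is quaternary and cannot epimerise.

Step 4
Reactants: 7 methyl (2S,4E)-2,6-dihydroxy-2,4-dimethylhex-4-enoate
Product: 8 methyl (2S,4E)-2,4-dimethyl-2,6-bis(triethylsilyloxy)hex-4-enoate
Conditions: Et3SiOTf (2.5 equiv), 2,6-lutidine, CH2Cl2, −78 → 0 °C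
Reagents that add atoms: triethylsilyl triflate, CC[Si](CC)(CC)OS(=O)(=O)C(F)(F)F
Why: Silyl triflate silylation, reactive enough for the tertiary α-hydroxy ester; capping this oxygen prevents the γ-alkoxide from closing a tetronic acid after step 5 and later keeps it from competing for the epoxide.

Step 5
Reactants: 8 methyl (2S,4E)-2,4-dimethyl-2,6-bis(triethylsilyloxy)hex-4-enoate
Product: 9 methyl (4S,6E)-4,6-dimethyl-3-oxo-4,8-bis(triethylsilyloxy)oct-6-enoate
Conditions: methyl acetate (3.2 equiv), LiN(iPr)2 (3.2 equiv), THF, −78 °C; then 8, −78 → −30 °C; aq. NH4Cl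
Reagents that add atoms: methyl acetate, COC(C)=O
Why: Crossed Claisen condensation: ester 8 has no α-hydrogen and an inductively activated carbonyl, so the lithium enolate of methyl acetate adds and the β-keto ester is drawn out of the equilibrium as its enolate; low temperature suppresses self-condensation of methyl acetate.

Step 6
Reactants: 9 methyl (4S,6E)-4,6-dimethyl-3-oxo-4,8-bis(triethylsilyloxy)oct-6-enoate
Product: 11 methyl (4S,6E)-8-hydroxy-3-(methoxyimino)-4,6-dimethyl-4-(triethylsilyloxy)oct-6-enoate, via bis-silyl oxime ether 10 (not isolated)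
Conditions: MeONH2·HCl, pyridine, CH2Cl2, rt; then MeOH, PPTS, rt
Reagents that add atoms: O-methylhydroxylamine hydrochloride, CON.Cl
Why: Oxime ether condensation at the ketone (the ester is inert), then PPTS-catalysed methanolysis of the primary silyl ether, which is far faster than that of the hindered tertiary one; the E/Z mixture at C=N is irrelevant because the group is cleaved in step 8.

Step 7
Reactants: 11 methyl (4S,6E)-8-hydroxy-3-(methoxyimino)-4,6-dimethyl-4-(triethylsilyloxy)oct-6-enoate
Product: 12 methyl (4S)-5-[(2R,3R)-3-(hydroxymethyl)-2-methyloxiran-2-yl]-3-(methoxyimino)-4-methyl-4-(triethylsilyloxy)pentanoate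
Conditions: Ti(OiPr)4 (0.3 equiv), D-(−)-diethyl tartrate (0.36 equiv), tBuOOH, 4 Å MS, CH2Cl2, −20 °C
Reagents that add atoms: tert-butyl hydroperoxide, CC(C)(C)OO
Why: Sharpless asymmetric epoxidation: with D-(−)-diethyl tartrate an E-allylic alcohol of this substitution pattern gives the (2R,3R)-2,3-epoxy alcohol under reagent control, independent of remote C4; oxime ether, ester and silyl ether are not affected.

Step 8
Reactants: 12 methyl (4S)-5-[(2R,3R)-3-(hydroxymethyl)-2-methyloxiran-2-yl]-3-(methoxyimino)-4-methyl-4-(triethylsilyloxy)pentanoate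
Product: 13 methyl (4S)-3-hydroperoxy-5-[(2R,3R)-3-(hydroxymethyl)-2-methyloxiran-2-yl]-3-methoxy-4-methyl-4-(triethylsilyloxy)pentanoate (both C3 epimers)
Conditions: O3, CH2Cl2/MeOH (3:1), NaHCO3, −78 → −40 °C; N2 purge, no reductive work-up
Reagents that add atoms: ozone, [O-][O+]=O; methanol, CO
Why: Griesbaum-type ozonolysis of an O-methyl ketoxime: ozone cleaves C=N to the C3 carbonyl oxide (Criegee intermediate) and methyl nitrite, and methanol traps the carbonyl oxide as the α-methoxy hydroperoxide under neutral, cold conditions that the epoxide survives; no C=C bond is left to compete and both C3 epimers are acceptable.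

Step 9
Reactants: 13 methyl (4S)-3-hydroperoxy-5-[(2R,3R)-3-(hydroxymethyl)-2-methyloxiran-2-yl]-3-methoxy-4-methyl-4-(triethylsilyloxy)pentanoate
Product: 14 methyl 2-[(4S,6S)-6-[(1R)-1,2-dihydroxyethyl]-3-methoxy-4,6-dimethyl-4-(triethylsilyloxy)-1,2-dioxan-3-yl]acetate (both C3 epimers)
Conditions: Yb(OTf)3 (20 mol %), 4 Å MS, CH2Cl2, 0 °C → rt
Reagents that add atoms: none
Why: Yb(OTf)3 binds the epoxide oxygen (helped by the neighbouring C8 hydroxyl) and polarises the C6–O bond, and the terminal oxygen of the C3 hydroperoxide attacks C6 from the rear in a borderline SN2 opening. The closest known reaction types are the acid-promoted intramolecular opening of an epoxide by a hydroperoxide to a cyclic peroxide and the acid-catalysed perhydrolysis of trisubstituted epoxides at the tertiary carbon with inversion. The 1,2-dioxane closes in the 6-exo-tet mode (O–O–C6–C5–C4–C3), with the epoxide oxygen left outside the ring as the C7 hydroxyl. The one stereocentre created, C6–O, is fixed by backside attack on the (2R,3R)-epoxide of step 7, so it is under reagent control from the tartrate and independent of C4 and of the C3 epimer mixture; C7 keeps its configuration and is destroyed in step 10. The step needs regioselectivity for C6 over C7 and chemoselectivity for epoxide activation over ionisation of the peroxyketal: C6 is tertiary and is the exo carbon (attack at C7 would be a 7-endo closure at a secondary carbon), and the peroxyketal carbon is flanked by an ester-bearing CH2 and a silyloxy-substituted quaternary carbon, both of which disfavour its ionisation by a mild lanthanide triflate. The C4 oxygen is silylated and cannot compete as a nucleophile.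

Step 10
Reactants: 14 methyl 2-[(4S,6S)-6-[(1R)-1,2-dihydroxyethyl]-3-methoxy-4,6-dimethyl-4-(triethylsilyloxy)-1,2-dioxan-3-yl]acetate
Product: 15 methyl 2-[(4S,6S)-6-formyl-3-methoxy-4,6-dimethyl-4-(triethylsilyloxy)-1,2-dioxan-3-yl]acetate
Conditions: NaIO4, THF/pH 7 buffer, 0 °C → rt
Reagents that add atoms: none
Why: Periodate glycol cleavage (Malaprade reaction) removes C8 as formaldehyde; the neutral oxidant leaves the O–O bond, peroxyketal and silyl ether alone, and the aldehyde cannot enolise because C6 is quaternary.

Step 11
Reactants: 16 9-phenylnonanoic acid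
Product: 17 9-phenylnonan-1-ol
Conditions: LiAlH4, THF, 0 °C → rt
Reagents that add atoms: none
Why: Hydride reduction of a carboxylic acid to the primary alcohol; no other functional group is present.

Step 12
Reactants: 17 9-phenylnonan-1-ol
Product: 18 (9-bromononyl)benzene
Conditions: CBr4, PPh3, CH2Cl2, 0 °C
Reagents that add atoms: carbon tetrabromide, BrC(Br)(Br)Br
Why: Appel reaction: the alkoxyphosphonium ion is displaced by bromide in an SN2 step at the primary carbon.

Step 13
Reactants: 18 (9-bromononyl)benzene
Product: 19 triphenyl(9-phenylnonyl)phosphonium bromide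
Conditions: PPh3, MeCN, reflux
Reagents that add atoms: triphenylphosphine, c1ccc(cc1)P(c1ccccc1)c1ccccc1
Why: SN2 quaternisation of triphenylphosphine by the primary bromide gives the Wittig salt.

Step 14
Reactants: 19 triphenyl(9-phenylnonyl)phosphonium bromide; 15 methyl 2-[(4S,6S)-6-formyl-3-methoxy-4,6-dimethyl-4-(triethylsilyloxy)-1,2-dioxan-3-yl]acetate
Product: 21 methyl 2-[(4S,6S)-3-methoxy-4,6-dimethyl-6-[(1Z)-10-phenyldec-1-en-1-yl]-4-(triethylsilyloxy)-1,2-dioxan-3-yl]acetate, via phosphorus ylide 20 (not isolated)
Conditions: 19 (1.3 equiv), NaN(SiMe3)2 (1.2 equiv), THF, −78 → 0 °C; then 15, −78 → −20 °C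
Reagents that add atoms: none
Why: Wittig olefination with the non-stabilised ylide 20; a slight deficit of base relative to 19 leaves no free amide to deprotonate C2, and at −78 °C addition to the aldehyde should outpace attack on the hindered di-tertiary peroxide; the alkene geometry is erased in step 15, and C3 still has no hydrogen, so base-induced peroxide fragmentation has no entry.

Step 15
Reactants: 21 methyl 2-[(4S,6S)-3-methoxy-4,6-dimethyl-6-[(1Z)-10-phenyldec-1-en-1-yl]-4-(triethylsilyloxy)-1,2-dioxan-3-yl]acetate
Product: 22 methyl 2-[(4S,6R)-3-methoxy-4,6-dimethyl-6-(10-phenyldecyl)-4-(triethylsilyloxy)-1,2-dioxan-3-yl]acetate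
Conditions: KO2CN=NCO2K, AcOH, CH2Cl2/MeOH, 0 °C → rt (repeated charges)
Reagents that add atoms: none
Why: Diimide reduction: concerted syn transfer of two hydrogens from HN=NH generated in situ saturates the C=C bond without cleaving the O–O bond, which catalytic hydrogenation would not spare; several charges are expected to be needed for the hindered alkene (the C6 descriptor changes from S to R only because the CIP priorities change).

Step 16
Reactants: 22 methyl 2-[(4S,6R)-3-methoxy-4,6-dimethyl-6-(10-phenyldecyl)-4-(triethylsilyloxy)-1,2-dioxan-3-yl]acetate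
Product: 23 methyl 2-[(3S,4S,6R)-4,6-dimethyl-6-(10-phenyldecyl)-4-(triethylsilyloxy)-1,2-dioxan-3-yl]acetate
Conditions: Et3SiH (5 equiv), TMSOTf (1.2 equiv), CH2Cl2, −78 °C
Reagents that add atoms: none
Why: Ionic hydrogenation of a peroxyketal (silane reduction of a peroxycarbenium ion): TMSOTf removes the exocyclic methoxy group so that both C3 epimers converge on one planar ion, and Et3SiH is expected to deliver hydride axially, anti to the axial C4 silyloxy group, through the chair-like transition state that keeps the C4 and C6 methyl groups equatorial, giving 3S with the acetate arm cis to the C4 oxygen; attack on the other face would require both methyl groups to be syn-axial.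

Step 17
Reactants: 23 methyl 2-[(3S,4S,6R)-4,6-dimethyl-6-(10-phenyldecyl)-4-(triethylsilyloxy)-1,2-dioxan-3-yl]acetate
Product: 25 (3R,4aS,7aS)-3,4a-dimethyl-3-(10-phenyldecyl)tetrahydro-3H-furo[3,2-c][1,2]dioxin-6(4H)-one (CNP0407146.3), via hydroxy ester 24 (not isolated)
Conditions: HF·pyridine, THF, 0 °C → rt; then TsOH·H2O (cat.), CH2Cl2, rt
Reagents that add atoms: none
Why: Fluoride cleavage of the tertiary silyl ether, then acid-catalysed 5-exo-trig lactonisation of γ-hydroxy ester 24, whose axial hydroxyl and equatorial acetate arm are cis on adjacent carbons; no base is used, so the β-peroxy lactone is not exposed to E1cB or Kornblum–DeLaMare cleavage, and no stereocentre is touched.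

## Compound list

1 | (R)-lactic acid | C[C@@H](O)C(=O)O | starting material
2 | pivalaldehyde | CC(C)(C)C=O | starting material
3 | (2R,5R)-2-tert-butyl-5-methyl-1,3-dioxolan-4-one | C[C@H]1O[C@@H](C(C)(C)C)OC1=O | intermediate
4 | (E)-4-chloro-3-methylbut-2-en-1-yl acetate | CC(=O)OC/C=C(C)/CCl | starting material
5 | lithium (2R)-2-tert-butyl-5-methyl-1,3-dioxol-4-olate (lithium enolate of 3) | CC1=C([O-])O[C@H](C(C)(C)C)O1.[Li+] | intermediate (not isolated)
6 | (2R,5S)-5-[(2E)-4-acetoxy-2-methylbut-2-en-1-yl]-2-tert-butyl-5-methyl-1,3-dioxolan-4-one | C[C@@]1(C/C(C)=C/COC(C)=O)O[C@@H](C(C)(C)C)OC1=O | intermediate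
7 | methyl (2S,4E)-2,6-dihydroxy-2,4-dimethylhex-4-enoate | COC(=O)[C@@](C)(O)C/C(C)=C/CO | intermediate
8 | methyl (2S,4E)-2,4-dimethyl-2,6-bis(triethylsilyloxy)hex-4-enoate | COC(=O)[C@@](C)(O[Si](CC)(CC)CC)C/C(C)=C/CO[Si](CC)(CC)CC | intermediate
9 | methyl (4S,6E)-4,6-dimethyl-3-oxo-4,8-bis(triethylsilyloxy)oct-6-enoate | COC(=O)CC(=O)[C@@](C)(O[Si](CC)(CC)CC)C/C(C)=C/CO[Si](CC)(CC)CC | intermediate
10 | methyl (4S,6E)-3-(methoxyimino)-4,6-dimethyl-4,8-bis(triethylsilyloxy)oct-6-enoate (E/Z at C=N) | COC(=O)CC(=NOC)[C@@](C)(O[Si](CC)(CC)CC)C/C(C)=C/CO[Si](CC)(CC)CC | intermediate (not isolated)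
11 | methyl (4S,6E)-8-hydroxy-3-(methoxyimino)-4,6-dimethyl-4-(triethylsilyloxy)oct-6-enoate (E/Z at C=N) | COC(=O)CC(=NOC)[C@@](C)(O[Si](CC)(CC)CC)C/C(C)=C/CO | intermediate
12 | methyl (4S)-5-[(2R,3R)-3-(hydroxymethyl)-2-methyloxiran-2-yl]-3-(methoxyimino)-4-methyl-4-(triethylsilyloxy)pentanoate (E/Z at C=N) | COC(=O)CC(=NOC)[C@@](C)(O[Si](CC)(CC)CC)C[C@@]1(C)O[C@@H]1CO | intermediate
13 | methyl (4S)-3-hydroperoxy-5-[(2R,3R)-3-(hydroxymethyl)-2-methyloxiran-2-yl]-3-methoxy-4-methyl-4-(triethylsilyloxy)pentanoate (both C3 epimers) | COC(=O)CC(OC)(OO)[C@@](C)(O[Si](CC)(CC)CC)C[C@@]1(C)O[C@@H]1CO | intermediate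
14 | methyl 2-[(4S,6S)-6-[(1R)-1,2-dihydroxyethyl]-3-methoxy-4,6-dimethyl-4-(triethylsilyloxy)-1,2-dioxan-3-yl]acetate (both C3 epimers) | C[C@@]1([C@H](O)CO)C[C@](C)(O[Si](CC)(CC)CC)C(OC)(CC(=O)OC)OO1 | intermediate
15 | methyl 2-[(4S,6S)-6-formyl-3-methoxy-4,6-dimethyl-4-(triethylsilyloxy)-1,2-dioxan-3-yl]acetate (both C3 epimers) | C[C@@]1(C=O)C[C@](C)(O[Si](CC)(CC)CC)C(OC)(CC(=O)OC)OO1 | intermediate
16 | 9-phenylnonanoic acid | OC(=O)CCCCCCCCc1ccccc1 | starting material
17 | 9-phenylnonan-1-ol | OCCCCCCCCCc1ccccc1 | intermediate
18 | (9-bromononyl)benzene | BrCCCCCCCCCc1ccccc1 | intermediate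
19 | triphenyl(9-phenylnonyl)phosphonium bromide | [Br-].c1ccc(cc1)CCCCCCCCC[P+](c1ccccc1)(c1ccccc1)c1ccccc1 | intermediate
20 | triphenyl(9-phenylnonylidene)phosphorane | c1ccc(cc1)CCCCCCCCC=P(c1ccccc1)(c1ccccc1)c1ccccc1 | intermediate (not isolated)
21 | methyl 2-[(4S,6S)-3-methoxy-4,6-dimethyl-6-[(1Z)-10-phenyldec-1-en-1-yl]-4-(triethylsilyloxy)-1,2-dioxan-3-yl]acetate (both C3 epimers) | C[C@@]1(/C=C\CCCCCCCCc2ccccc2)C[C@](C)(O[Si](CC)(CC)CC)C(OC)(CC(=O)OC)OO1 | intermediate
22 | methyl 2-[(4S,6R)-3-methoxy-4,6-dimethyl-6-(10-phenyldecyl)-4-(triethylsilyloxy)-1,2-dioxan-3-yl]acetate (both C3 epimers) | C[C@@]1(CCCCCCCCCCc2ccccc2)C[C@](C)(O[Si](CC)(CC)CC)C(OC)(CC(=O)OC)OO1 | intermediate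
23 | methyl 2-[(3S,4S,6R)-4,6-dimethyl-6-(10-phenyldecyl)-4-(triethylsilyloxy)-1,2-dioxan-3-yl]acetate | C[C@@]1(CCCCCCCCCCc2ccccc2)C[C@](C)(O[Si](CC)(CC)CC)[C@H](CC(=O)OC)OO1 | intermediate
24 | methyl 2-[(3S,4S,6R)-4-hydroxy-4,6-dimethyl-6-(10-phenyldecyl)-1,2-dioxan-3-yl]acetate | C[C@@]1(CCCCCCCCCCc2ccccc2)C[C@](C)(O)[C@H](CC(=O)OC)OO1 | intermediate (not isolated)
25 | (3R,4aS,7aS)-3,4a-dimethyl-3-(10-phenyldecyl)tetrahydro-3H-furo[3,2-c][1,2]dioxin-6(4H)-one (CNP0407146.3; 3S,4S,6R in the numbering used here) | C[C@@]1(CCCCCCCCCCc2ccccc2)C[C@]2(C)OC(=O)C[C@@H]2OO1 | target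

## Step count and least certain steps

Total: 17 steps (14 in the main line, 3 for phosphonium salt 19). Longest linear sequence: 14 steps (steps 1–10 and 14–17).

**Step 9 (key step).** The most likely failure is Lewis-acid activation of the hydroperoxy ketal instead of the epoxide: loss of H2O2 or methanol from C3, or an acid-induced Criegee-type rearrangement of the tertiary hydroperoxide. Both functions are Lewis basic and the substrate is crowded at C3–C4.

The fallback reverses the order of bond formation. It sets out from β-keto ester 9 and returns at 14.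
- PPTS in methanol frees the allylic alcohol, giving methyl (4S,6E)-8-hydroxy-4,6-dimethyl-3-oxo-4-(triethylsilyloxy)oct-6-enoate F1.
- Sharpless epoxidation with D-(−)-diethyl tartrate gives the epoxy ketone methyl (4S)-5-[(2R,3R)-3-(hydroxymethyl)-2-methyloxiran-2-yl]-4-methyl-3-oxo-4-(triethylsilyloxy)pentanoate F2.
- Ethereal H2O2 with catalytic phosphomolybdic acid H3PMo12O40 opens the epoxide at the tertiary carbon with inversion to the open C6 hydroperoxide methyl (4S,6S,7R)-6-hydroperoxy-7,8-dihydroxy-4,6-dimethyl-3-oxo-4-(triethylsilyloxy)octanoate F3.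
- F3 adds to the C3 ketone to give the cyclic peroxy hemiketal methyl 2-[(4S,6S)-6-[(1R)-1,2-dihydroxyethyl]-3-hydroxy-4,6-dimethyl-4-(triethylsilyloxy)-1,2-dioxan-3-yl]acetate F4.
- Methanol with a trace of TsOH converts F4 into 14.

The same ring with the same C6 configuration results, but the C6–O bond is made intermolecularly and the ring is closed at C3.

**Step 8.** The most likely failure is slow cleavage of the hindered, electron-poor C=N bond. This would force long ozone exposure or a higher temperature, during which the product hydroperoxide may degrade.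

The fallback uses an alkene as the carbonyl oxide precursor. It sets out from 9 and returns at 13.
- Petasis methylenation of the ketone with Cp2TiMe2 gives methyl (4S,6E)-4,6-dimethyl-3-methylidene-4,8-bis(triethylsilyloxy)oct-6-enoate F5.
- PPTS in methanol gives methyl (4S,6E)-8-hydroxy-4,6-dimethyl-3-methylidene-4-(triethylsilyloxy)oct-6-enoate F6.
- Sharpless epoxidation with D-(−)-diethyl tartrate gives methyl (4S)-5-[(2R,3R)-3-(hydroxymethyl)-2-methyloxiran-2-yl]-4-methyl-3-methylidene-4-(triethylsilyloxy)pentanoate F7.
- Ozonolysis of the 1,1-disubstituted alkene in CH2Cl2/MeOH gives 13, the classical alkene route to α-methoxy hydroperoxides.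

The more substituted carbonyl oxide is normally favoured, but the two inductively withdrawing neighbours of C3 make the direction of fragmentation less certain, which is why this is the reserve and not the main route.

**Step 16.** The most likely failure is poor facial selectivity of hydride delivery. The preferred chair places the C4 silyloxy group axial, whereas hyperconjugation favours the half-chair with the C4 methyl group axial; the two effects oppose each other.

The fallback sets C3 under thermodynamic and tether control. It sets out from 22 and returns at 25.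
- The reduction is run without relying on selectivity and gives 23 together with its C3 epimer, methyl 2-[(3R,4S,6R)-4,6-dimethyl-6-(10-phenyldecyl)-4-(triethylsilyloxy)-1,2-dioxan-3-yl]acetate F8.
- HF·pyridine gives 24 and methyl 2-[(3R,4S,6R)-4-hydroxy-4,6-dimethyl-6-(10-phenyldecyl)-1,2-dioxan-3-yl]acetate F9.
- Et2NH in CF3CH2OH equilibrates the two β-peroxy esters by retro-oxa-Michael/oxa-Michael reaction through the open hydroperoxy enoate methyl (2E,4S,6R)-6-hydroperoxy-4-hydroxy-4,6-dimethyl-16-phenylhexadec-2-enoate F10.
- Catalytic TsOH then lactonises only 24, in which the arm is cis to the hydroxyl, to 25; recovered F9 is recycled.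

**Step 14.** The most likely failure is base-triggered degradation: deprotonation at C2 with expulsion of the C3 peroxide oxygen, or attack of the ylide on the O–O bond. The neopentyl-type aldehyde is also sluggish.

The fallback is a Julia–Kocienski olefination in Barbier mode, so that the carbanion is trapped as it forms. It sets out from alcohol 17 and aldehyde 15 and returns at 22.
- Mitsunobu reaction of 17 with 1-phenyl-1H-tetrazole-5-thiol gives 1-phenyl-5-[(9-phenylnonyl)sulfanyl]-1H-tetrazole F11.
- (NH4)6Mo7O24/H2O2 oxidises it to 1-phenyl-5-[(9-phenylnonyl)sulfonyl]-1H-tetrazole F12.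
- KN(SiMe3)2 is added at −78 °C to a mixture of F12 and 15 to give methyl 2-[(4S,6S)-3-methoxy-4,6-dimethyl-6-[(1E)-10-phenyldec-1-en-1-yl]-4-(triethylsilyloxy)-1,2-dioxan-3-yl]acetate F13.
- Diimide reduction as in step 15 gives 22.

## Further compounds

F1 | step 9 | methyl (4S,6E)-8-hydroxy-4,6-dimethyl-3-oxo-4-(triethylsilyloxy)oct-6-enoate | COC(=O)CC(=O)[C@@](C)(O[Si](CC)(CC)CC)C/C(C)=C/CO
F2 | step 9 | methyl (4S)-5-[(2R,3R)-3-(hydroxymethyl)-2-methyloxiran-2-yl]-4-methyl-3-oxo-4-(triethylsilyloxy)pentanoate | COC(=O)CC(=O)[C@@](C)(O[Si](CC)(CC)CC)C[C@@]1(C)O[C@@H]1CO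
F3 | step 9 | methyl (4S,6S,7R)-6-hydroperoxy-7,8-dihydroxy-4,6-dimethyl-3-oxo-4-(triethylsilyloxy)octanoate | COC(=O)CC(=O)[C@@](C)(O[Si](CC)(CC)CC)C[C@](C)(OO)[C@H](O)CO
F4 | step 9 | methyl 2-[(4S,6S)-6-[(1R)-1,2-dihydroxyethyl]-3-hydroxy-4,6-dimethyl-4-(triethylsilyloxy)-1,2-dioxan-3-yl]acetate (both C3 epimers) | C[C@@]1([C@H](O)CO)C[C@](C)(O[Si](CC)(CC)CC)C(O)(CC(=O)OC)OO1
F5 | step 8 | methyl (4S,6E)-4,6-dimethyl-3-methylidene-4,8-bis(triethylsilyloxy)oct-6-enoate | COC(=O)CC(=C)[C@@](C)(O[Si](CC)(CC)CC)C/C(C)=C/CO[Si](CC)(CC)CC
F6 | step 8 | methyl (4S,6E)-8-hydroxy-4,6-dimethyl-3-methylidene-4-(triethylsilyloxy)oct-6-enoate | COC(=O)CC(=C)[C@@](C)(O[Si](CC)(CC)CC)C/C(C)=C/CO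
F7 | step 8 | methyl (4S)-5-[(2R,3R)-3-(hydroxymethyl)-2-methyloxiran-2-yl]-4-methyl-3-methylidene-4-(triethylsilyloxy)pentanoate | COC(=O)CC(=C)[C@@](C)(O[Si](CC)(CC)CC)C[C@@]1(C)O[C@@H]1CO
F8 | step 16 | methyl 2-[(3R,4S,6R)-4,6-dimethyl-6-(10-phenyldecyl)-4-(triethylsilyloxy)-1,2-dioxan-3-yl]acetate | C[C@@]1(CCCCCCCCCCc2ccccc2)C[C@](C)(O[Si](CC)(CC)CC)[C@@H](CC(=O)OC)OO1
F9 | step 16 | methyl 2-[(3R,4S,6R)-4-hydroxy-4,6-dimethyl-6-(10-phenyldecyl)-1,2-dioxan-3-yl]acetate | C[C@@]1(CCCCCCCCCCc2ccccc2)C[C@](C)(O)[C@@H](CC(=O)OC)OO1
F10 | step 16 | methyl (2E,4S,6R)-6-hydroperoxy-4-hydroxy-4,6-dimethyl-16-phenylhexadec-2-enoate | COC(=O)/C=C/[C@@](C)(O)C[C@](C)(OO)CCCCCCCCCCc1ccccc1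
F11 | step 14 | 1-phenyl-5-[(9-phenylnonyl)sulfanyl]-1H-tetrazole | c1ccc(cc1)CCCCCCCCCSc1nnnn1-c1ccccc1
F12 | step 14 | 1-phenyl-5-[(9-phenylnonyl)sulfonyl]-1H-tetrazole | c1ccc(cc1)CCCCCCCCCS(=O)(=O)c1nnnn1-c1ccccc1
F13 | step 14 | methyl 2-[(4S,6S)-3-methoxy-4,6-dimethyl-6-[(1E)-10-phenyldec-1-en-1-yl]-4-(triethylsilyloxy)-1,2-dioxan-3-yl]acetate (both C3 epimers) | C[C@@]1(/C=C/CCCCCCCCc2ccccc2)C[C@](C)(O[Si](CC)(CC)CC)C(OC)(CC(=O)OC)OO1
A1 | alternative 1 | (3S,4aS,7aS)-3,4a-dimethyl-3-(10-phenyldec-1-yn-1-yl)tetrahydro-3H-furo[3,2-c][1,2]dioxin-6(4H)-one | C[C@@]1(C#CCCCCCCCCc2ccccc2)C[C@]2(C)OC(=O)C[C@@H]2OO1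
A2 | alternative 1 | tert-butyl (3S)-3-hydroperoxy-4-methylpent-4-enoate | CC(=C)[C@@H](OO)CC(=O)OC(C)(C)C
A3 | alternative 1 | (12,12-dimethoxytridec-10-yn-1-yl)benzene | CC(OC)(OC)C#CCCCCCCCCc1ccccc1
A4 | alternative 2 | 3-(hydroxymethyl)-4-iodo-3,4a-dimethyltetrahydro-3H-furo[3,2-c][1,2]dioxin-6(4H)-one (C5-iodo lactone, configuration as in the SMILES) | C[C@@]1(CO)[C@@H](I)[C@]2(C)OC(=O)C[C@@H]2OO1
A5 | alternative 2 | methyl 2-[(3S,6S)-6-(hydroxymethyl)-4,6-dimethyl-3,6-dihydro-1,2-dioxin-3-yl]acetate | C[C@@]1(CO)C=C(C)[C@H](CC(=O)OC)OO1
A6 | alternative 3 | tert-butyl 2-[(3S,6R)-4,6-dimethyl-6-(10-phenyldecyl)-3,6-dihydro-1,2-dioxin-3-yl]acetate | C[C@@]1(CCCCCCCCCCc2ccccc2)C=C(C)[C@H](CC(=O)OC(C)(C)C)OO1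
A7 | alternative 3 | tert-butyl (3S)-4-methyl-3-{[(3R)-3-methyl-13-phenyltridec-1-en-3-yl]peroxy}pent-4-enoate | C=C[C@@](C)(CCCCCCCCCCc1ccccc1)OO[C@@H](CC(=O)OC(C)(C)C)C(C)=C
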